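The synthesis rests on the bond between C2 of the γ-pyrone (chromone) ring and the benzylic CH2 of the resorcylic acid ring. Two native features are exploited: the CH2 sits ortho to the CO2H on the benzene ring, so the carboxylate itself supports a lateral benzylic carbanion, and C2 is the β-carbon of the vinylogous ester O1–C2=C3–C4=O, so a sulfonyl group there is displaced by addition–elimination. In one operation the dilithiated 2,4-dimethoxy-6-methylbenzoic acid and 5-heptyl-2-methanesulfonyl-7-methoxychromone, made in five steps from 5-heptylresorcinol, give the whole skeleton with the free acid already in place; one global demethylation then delivers siphulin.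

Key step: step 6

Remark: the target has no stereocentre and is achiral, so its SMILES defines it completely and no stereocontrol is required.

Step 1
Reactants: 1 5-heptylbenzene-1,3-diol (5-heptylresorcinol)
Product: 3 1-(2-heptyl-4,6-dihydroxyphenyl)ethan-1-one, via ketiminium chloride 2 (not isolated)
Conditions: MeCN, ZnCl2, HCl (g), Et2O, 0 °C → rt; then H2O, reflux
Reagents that add atoms: acetonitrile CC#N; water O
Why: Houben–Hoesch acylation, in which the ZnCl2/HCl-activated nitrile should attack the resorcinol at C4 (para to one hydroxyl, ortho to the other, the orcinol → orcacetophenone pattern) and the ketiminium salt is hydrolysed to the ketone.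

Step 2
Reactants: 3 1-(2-heptyl-4,6-dihydroxyphenyl)ethan-1-one
Product: 4 1-(2-heptyl-6-hydroxy-4-methoxyphenyl)ethan-1-one
Conditions: MeI (1.05 equiv), K2CO3 (1.1 equiv), acetone, reflux
Reagents that add atoms: iodomethane CI
Why: Williamson ether synthesis, selective because the 6-OH is held in an intramolecular hydrogen bond to the acetyl oxygen, so one equivalent of MeI should alkylate only the free 4-OH.

Step 3
Reactants: 4 1-(2-heptyl-6-hydroxy-4-methoxyphenyl)ethan-1-one
Product: 5 5-heptyl-4-hydroxy-7-methoxy-2H-chromene-2-thione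
Conditions: CS2, t-BuOK (3 equiv), THF, 0 °C → rt; then 10% aq. H2SO4
Reagents that add atoms: carbon disulfide S=C=S
Why: Dithiocarboxylation of the ketone enolate with CS2, followed on acidification by cyclisation of the phenol onto the dithioacid with loss of H2S, the standard entry to 4-hydroxy-2-thioxochromenes from 2-hydroxyacetophenones.

Step 4
Reactants: 5 5-heptyl-4-hydroxy-7-methoxy-2H-chromene-2-thione
Product: 6 5-heptyl-7-methoxy-2-(methylsulfanyl)-4H-chromen-4-one
Conditions: MeI, K2CO3, acetone, rt
Reagents that add atoms: iodomethane CI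
Why: S-alkylation of the ambident thione anion (soft sulfur is preferred over the 4-oxygen), which fixes the 4-pyranone tautomer as a vinylogous thioester.

Step 5
Reactants: 6 5-heptyl-7-methoxy-2-(methylsulfanyl)-4H-chromen-4-one
Product: 7 5-heptyl-2-(methanesulfonyl)-7-methoxy-4H-chromen-4-one
Conditions: mCPBA (2.2 equiv), CH2Cl2, 0 °C → rt
Reagents that add atoms: mCPBA OOC(=O)c1cccc(Cl)c1
Why: Peracid oxidation of the sulfide to the sulfone; the electron-poor C2=C3 bond and the methoxyarene should not be attacked under these conditions.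

Step 6
Reactants: 7 5-heptyl-2-(methanesulfonyl)-7-methoxy-4H-chromen-4-one, 8 2,4-dimethoxy-6-methylbenzoic acid
Product: 10 2-[(5-heptyl-7-methoxy-4-oxo-4H-chromen-2-yl)methyl]-4,6-dimethoxybenzoic acid, via dilithiated benzoate 9 (not isolated)
Conditions: 8 (2.2 equiv), LDA (4.5 equiv), THF, –78 → 0 °C; then 7 added at –78 °C, → –40 °C; 1 M HCl
Reagents that add atoms: none
Why: Conjugate addition–elimination (SNV) of a laterally lithiated benzoate: LDA removes the acid proton and then a benzylic proton of 8 (the ortho carboxylate stabilises the carbanion), the benzylic carbon of 9 adds to C2 of 7, and the resulting C3 enolate expels methanesulfinate to restore the γ-pyrone ring. The closest known reactions are the displacement of 2-sulfonyl- and 2-sulfinylchromones by amines and the Michael stage of toluate-anion additions to β-alkoxy enones (Staunton–Weinreb). No ring is closed and no stereocentre is formed. The step needs attack at C2 and not at the C4 carbonyl, which the LUMO-lowering sulfonyl group at C2 and the peri 5-heptyl group shielding C4 should secure, and lateral instead of ring metalation of 8, which LDA under equilibrating conditions should give. Because the carboxyl group is carried as its lithium salt and not as an ester, neither the C3 enolate nor the product anion can close onto it, so no Claisen-type naphthol annulation is possible. The second equivalent of 9 deprotonates the doubly activated CH2 of the product and so prevents a second addition; acid work-up returns 10 and unreacted 8.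

Step 7
Reactants: 10 2-[(5-heptyl-7-methoxy-4-oxo-4H-chromen-2-yl)methyl]-4,6-dimethoxybenzoic acid
Product: 11 siphulin, 2-[(5-heptyl-7-hydroxy-4-oxo-4H-chromen-2-yl)methyl]-4,6-dihydroxybenzoic acid
Conditions: BBr3 (8 equiv), CH2Cl2, –78 °C → rt; then ice–H2O
Reagents that add atoms: none
Why: Lewis-acid ether cleavage, in which BBr3 complexes each aryl methyl ether and bromide removes the methyl group by SN2; kept at or below room temperature with a cold aqueous quench, the resorcylic acid should survive without decarboxylation.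

Compound list
1 | 5-heptylbenzene-1,3-diol (5-heptylresorcinol) | CCCCCCCc1cc(O)cc(O)c1 | starting material
2 | 1-(2-heptyl-4,6-dihydroxyphenyl)ethan-1-iminium chloride | CCCCCCCc1cc(O)cc(O)c1C(C)=[NH2+].[Cl-] | intermediate
3 | 1-(2-heptyl-4,6-dihydroxyphenyl)ethan-1-one | CCCCCCCc1cc(O)cc(O)c1C(C)=O | intermediate
4 | 1-(2-heptyl-6-hydroxy-4-methoxyphenyl)ethan-1-one | CCCCCCCc1cc(OC)cc(O)c1C(C)=O | intermediate
5 | 5-heptyl-4-hydroxy-7-methoxy-2H-chromene-2-thione | CCCCCCCc1cc(OC)cc2oc(=S)cc(O)c12 | intermediate
6 | 5-heptyl-7-methoxy-2-(methylsulfanyl)-4H-chromen-4-one | CCCCCCCc1cc(OC)cc2oc(SC)cc(=O)c12 | intermediate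
7 | 5-heptyl-2-(methanesulfonyl)-7-methoxy-4H-chromen-4-one | CCCCCCCc1cc(OC)cc2oc(S(C)(=O)=O)cc(=O)c12 | intermediate
8 | 2,4-dimethoxy-6-methylbenzoic acid | Cc1cc(OC)cc(OC)c1C(=O)O | starting material
9 | dilithium 2-methanidyl-4,6-dimethoxybenzoate (lithium 2-(lithiomethyl)-4,6-dimethoxybenzoate) | [Li+].[Li+].[CH2-]c1cc(OC)cc(OC)c1C(=O)[O-] | intermediate
10 | 2-[(5-heptyl-7-methoxy-4-oxo-4H-chromen-2-yl)methyl]-4,6-dimethoxybenzoic acid | CCCCCCCc1cc(OC)cc2oc(Cc3cc(OC)cc(OC)c3C(=O)O)cc(=O)c12 | intermediate
11 | siphulin, 2-[(5-heptyl-7-hydroxy-4-oxo-4H-chromen-2-yl)methyl]-4,6-dihydroxybenzoic acid | CCCCCCCc1cc(O)cc2oc(Cc3cc(O)cc(O)c3C(=O)O)cc(=O)c12 | target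

Total step count: 7. Longest linear sequence: 7 steps (1 → 3 → 4 → 5 → 6 → 7 → 10 → 11); acid 8 is purchased.

Steps most likely to fail

Step 6. The hard, strongly basic benzylic lithium may transfer a proton from the S-methyl group of 7 instead of adding, may attack the C4 carbonyl, or may reduce the sulfone by electron transfer. The fallback replaces the polar displacement by a palladium-catalysed C–S cross-coupling; it sets out from sulfide 6 (the oxidation is omitted) and comes back to the route at 11. Commercial methyl 2,4-dimethoxy-6-methylbenzoate F1 is laterally lithiated (LDA, THF, –78 °C) and transmetalated with ZnCl2 to the soft, non-basic [2-(methoxycarbonyl)-3,5-dimethoxybenzyl]zinc chloride F2. Negishi-type coupling of F2 with 6 (Pd(OAc)2, SPhos, THF, 25–50 °C) should give methyl 2-[(5-heptyl-7-methoxy-4-oxo-4H-chromen-2-yl)methyl]-4,6-dimethoxybenzoate F3. Excess BBr3 (CH2Cl2, –78 °C → rt) should then cleave the three aryl methyl ethers and the methyl ester in one operation to give 11.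

Step 7. Once the hydroxyl groups are unmasked, the electron-rich resorcylic acid may lose CO2 by ipso-protonation in the acidic medium, and the 7-methoxy group, deactivated by conjugation with C4=O, may be cleaved incompletely. The fallback changes the protecting groups to benzyl so that the last step is a neutral hydrogenolysis; it sets out from 3 and comes back at 11. 3 is benzylated at the free 4-OH (BnBr, K2CO3, acetone) to 1-[4-(benzyloxy)-2-heptyl-6-hydroxyphenyl]ethan-1-one F4. F4 is taken through the operations of steps 3–5, via 7-(benzyloxy)-5-heptyl-4-hydroxy-2H-chromene-2-thione F5 and 7-(benzyloxy)-5-heptyl-2-(methylsulfanyl)-4H-chromen-4-one F6, to 7-(benzyloxy)-5-heptyl-2-(methanesulfonyl)-4H-chromen-4-one F7. Commercial methyl 2,4-dihydroxy-6-methylbenzoate F8 is benzylated (BnBr, K2CO3, DMF) to methyl 2,4-bis(benzyloxy)-6-methylbenzoate F9 and saponified (KOH, DMSO–H2O, 80 °C) to 2,4-bis(benzyloxy)-6-methylbenzoic acid F10. Dianion coupling of F10 with F7 under the conditions of step 6 should give 2-{[7-(benzyloxy)-5-heptyl-4-oxo-4H-chromen-2-yl]methyl}-4,6-bis(benzyloxy)benzoic acid F11. Hydrogenolysis (H2, Pd/C, EtOAc, rt) should then release 11.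

Step 1. The acylation may show poor regioselectivity (attack at C2 between the two hydroxyls) or run on to a second acylation. The fallback moves the regiocontrol to a sterically governed Friedel–Crafts reaction on the dimethyl ether; it sets out from 1 and comes back at 4. 1 is exhaustively methylated (Me2SO4, K2CO3, acetone) to 1-heptyl-3,5-dimethoxybenzene F12. Acetylation (AcCl, AlCl3, CH2Cl2, 0 °C) should avoid the hindered position between the two methoxy groups and give 1-(2-heptyl-4,6-dimethoxyphenyl)ethan-1-one F13. Chelation-controlled cleavage of the methoxy group ortho to the acetyl (BCl3, CH2Cl2, 0 °C) should then give 4.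

Further compounds
F1 | step 6 | methyl 2,4-dimethoxy-6-methylbenzoate | Cc1cc(OC)cc(OC)c1C(=O)OC
F2 | step 6 | [2-(methoxycarbonyl)-3,5-dimethoxybenzyl]zinc chloride | COC(=O)c1c(C[Zn]Cl)cc(OC)cc1OC
F3 | step 6 | methyl 2-[(5-heptyl-7-methoxy-4-oxo-4H-chromen-2-yl)methyl]-4,6-dimethoxybenzoate | CCCCCCCc1cc(OC)cc2oc(Cc3cc(OC)cc(OC)c3C(=O)OC)cc(=O)c12
F4 | step 7 | 1-[4-(benzyloxy)-2-heptyl-6-hydroxyphenyl]ethan-1-one | CCCCCCCc1cc(OCc2ccccc2)cc(O)c1C(C)=O
F5 | step 7 | 7-(benzyloxy)-5-heptyl-4-hydroxy-2H-chromene-2-thione | CCCCCCCc1cc(OCc3ccccc3)cc2oc(=S)cc(O)c12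
F6 | step 7 | 7-(benzyloxy)-5-heptyl-2-(methylsulfanyl)-4H-chromen-4-one | CCCCCCCc1cc(OCc3ccccc3)cc2oc(SC)cc(=O)c12
F7 | step 7 | 7-(benzyloxy)-5-heptyl-2-(methanesulfonyl)-4H-chromen-4-one | CCCCCCCc1cc(OCc3ccccc3)cc2oc(S(C)(=O)=O)cc(=O)c12
F8 | step 7 | methyl 2,4-dihydroxy-6-methylbenzoate | Cc1cc(O)cc(O)c1C(=O)OC
F9 | step 7 | methyl 2,4-bis(benzyloxy)-6-methylbenzoate | Cc1cc(OCc2ccccc2)cc(OCc2ccccc2)c1C(=O)OC
F10 | step 7 | 2,4-bis(benzyloxy)-6-methylbenzoic acid | Cc1cc(OCc2ccccc2)cc(OCc2ccccc2)c1C(=O)O
F11 | step 7 | 2-{[7-(benzyloxy)-5-heptyl-4-oxo-4H-chromen-2-yl]methyl}-4,6-bis(benzyloxy)benzoic acid | CCCCCCCc1cc(OCc4ccccc4)cc2oc(Cc3cc(OCc4ccccc4)cc(OCc4ccccc4)c3C(=O)O)cc(=O)c12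
F12 | step 1 | 1-heptyl-3,5-dimethoxybenzene | CCCCCCCc1cc(OC)cc(OC)c1
F13 | step 1 | 1-(2-heptyl-4,6-dimethoxyphenyl)ethan-1-one | CCCCCCCc1cc(OC)cc(OC)c1C(C)=O
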